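**Plan** (isochromanone numbering: C1 carbonyl, O2, C3 carbinol carbon, C4 benzylic CH2, C4a/C8a ring-fusion carbons, C8 phenol carbon)
1. Retrosynthesis: the phenol O–methyl bond is cut last and the lactone C1–O2 bond is traced back to a diisopropylamide. Then two C–C bonds are cut together, C4–C3 and C8a–C1, which leaves a 2-bromobenzyl bromide and an O-alkyl carbamate. The carbamate goes back to an alkynol and 1-bromooctane.
2. Enabling feature: the lactone atoms C3–O2–C1(=O) are an O-alkyl carbamate in disguise (C3 a chiral nucleophile after α-lithiation, C1 an acyl electrophile). The benzo ring offers C4 (benzylic electrophile) and C8a (aryl nucleophile between C4a and the oxygenated C8) in a 1,3 relation, with a bromine atom at C8a as temporary marker.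
3. Forward order: chain (alkyne alkylation, E-selective reduction, carbamoylation), arene partner (benzylic bromination), one-pot union of the two, then acid closes the six-membered lactone ring on the preformed benzene ring and BCl3 frees the phenol.
4. Stereochemistry: C3 (R) comes from (−)-sparteine-mediated removal of the pro-S proton and retentive benzylation; the E double bond comes from dissolving-metal reduction of the alkyne.

Key step: step 5

Remark: oct-7-yn-1-ol, 1-bromooctane, N,N-diisopropylcarbamoyl chloride, 2-bromo-3-methylanisole and (−)-sparteine are taken as commercially available.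

Step 1
Reactants: 1 oct-7-yn-1-ol; 2 1-bromooctane
Product: 3 hexadec-7-yn-1-ol
Conditions: n-BuLi (2.1 equiv), THF/DMPU, −78 °C to rt; then H2O
Reagents that add atoms: none
Why: Acetylide alkylation: after double deprotonation the acetylide carbon, more nucleophilic than the alkoxide oxygen, should displace the primary bromide by SN2 in the dipolar co-solvent and join the two C8 halves of the chain without forming a stereocenter.

Step 2
Reactants: 3 hexadec-7-yn-1-ol
Product: 4 (7E)-hexadec-7-en-1-ol
Conditions: Na, NH3(l), THF, −33 °C
Reagents that add atoms: none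
Why: Dissolving-metal reduction of the internal alkyne runs through a vinyl radical anion and vinyl anion that take the less crowded trans arrangement before protonation, which should set the E double bond while the alkoxide end stays inert.

Step 3
Reactants: 4 (7E)-hexadec-7-en-1-ol; 5 N,N-diisopropylcarbamoyl chloride
Product: 6 (7E)-hexadec-7-en-1-yl N,N-diisopropylcarbamate
Conditions: Et3N, DMAP (cat.), CH2Cl2, reflux
Reagents that add atoms: none
Why: Carbamoylation (nucleophilic acyl substitution at the carbamoyl chloride under DMAP catalysis) should turn the primary alcohol into the hindered carbamate that later directs α-lithiation and supplies the lactone carbonyl carbon, with the alkene unaffected.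

Step 4
Reactants: 7 2-bromo-1-methoxy-3-methylbenzene (2-bromo-3-methylanisole)
Product: 8 2-bromo-1-(bromomethyl)-3-methoxybenzene
Conditions: NBS, AIBN (cat.), PhCF3, 80 °C
Reagents that add atoms: N-bromosuccinimide, O=C1CCC(=O)N1Br
Why: Wohl–Ziegler radical bromination should attack the only benzylic C–H position, since the aryl bromide and the methyl ether are inert to the bromine radical chain and one equivalent of NBS limits double bromination.

Step 5
Reactants: 6 (7E)-hexadec-7-en-1-yl N,N-diisopropylcarbamate; 8 2-bromo-1-(bromomethyl)-3-methoxybenzene
Product: 12 N,N-diisopropyl-2-[(2R,8E)-2-hydroxyheptadec-8-en-1-yl]-6-methoxybenzamide, via lithiated carbamate 9 (not isolated), via bromoaryl carbamate 10 (not isolated), via aryllithium 11 (not isolated)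
Conditions: s-BuLi, (−)-sparteine, Et2O, −78 °C; then 8, −78 °C; then t-BuLi (2 equiv), −78 °C to rt; then H2O
Reagents that add atoms: none
Why: Proposed new method: the step merges two known anionic events into one formal [3+3] union in which the carbamate is a C3 nucleophile and C1 electrophile and bromide 8 is a C4 electrophile and latent C8a nucleophile; s-BuLi/(−)-sparteine removes the pro-S α-proton of 6 under direction by the carbamoyl oxygen to give the configurationally stable organolithium 9, which should displace the benzylic bromide of 8 by SN2 with retention at the carbanion carbon and so form the CH2–CH(O) bond in 10. Bromine–lithium exchange with t-BuLi then gives aryllithium 11, which attacks the carbamoyl carbon in a 6-exo-trig addition–elimination that expels the secondary alkoxide (1,5 O-to-C carbamoyl transfer) and forms the aryl–C(=O) bond. The closest known reaction types are the sparteine-mediated asymmetric α-lithiation–substitution of O-alkyl carbamates and the Parham cyclization or anionic Fries-type carbamoyl migration of aryllithiums, and what is new is their union on a 2-bromobenzyl bromide in one flask. No ring persists: the six-membered ring of the addition stage opens again as the alkoxide leaves, so the lactone ring is closed in step 6 by the oxygen set free here. The one new stereocenter (R, the later C3) is under reagent control by (−)-sparteine and is not touched by the organolithium stage that follows. The step needs benzylic substitution to outrun electron transfer and aryl bromine–lithium exchange by 9, which the chelated and weakly basic α-oxy organolithium at −78 °C should secure, and it needs acylation at the ring carbon between the methoxy group and the side chain, which the bromine atom fixes.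

Step 6
Reactants: 12 N,N-diisopropyl-2-[(2R,8E)-2-hydroxyheptadec-8-en-1-yl]-6-methoxybenzamide
Product: 13 (3R)-8-methoxy-3-[(6E)-pentadec-6-en-1-yl]-3,4-dihydro-1H-isochromen-1-one
Conditions: TsOH·H2O (1.5 equiv), PhMe, 100 °C
Reagents that add atoms: none
Why: Acid-promoted lactonization by intramolecular N-to-O acyl transfer: the C3 hydroxyl should add to the protonated amide in a 6-exo-trig closure and diisopropylammonium should leave, and since the C3–O bond stays intact the R configuration is kept.

Step 7
Reactants: 13 (3R)-8-methoxy-3-[(6E)-pentadec-6-en-1-yl]-3,4-dihydro-1H-isochromen-1-one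
Product: 14 (3R)-8-hydroxy-3-[(6E)-pentadec-6-en-1-yl]-3,4-dihydro-1H-isochromen-1-one
Conditions: BCl3, CH2Cl2, −78 to 0 °C; then H2O
Reagents that add atoms: none
Why: Chelation-assisted Lewis-acid ether cleavage: BCl3 binds between the lactone carbonyl and the peri methoxy oxygen and chloride removes the methyl group by SN2, which at low temperature should leave the lactone, the stereocenter and the isolated E alkene untouched.

**Compound list**
1 | oct-7-yn-1-ol | C#CCCCCCCO | starting material
2 | 1-bromooctane | CCCCCCCCBr | starting material
3 | hexadec-7-yn-1-ol | CCCCCCCCC#CCCCCCCO | intermediate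
4 | (7E)-hexadec-7-en-1-ol | CCCCCCCC/C=C/CCCCCCO | intermediate
5 | N,N-diisopropylcarbamoyl chloride | CC(C)N(C(C)C)C(=O)Cl | starting material
6 | (7E)-hexadec-7-en-1-yl N,N-diisopropylcarbamate | CCCCCCCC/C=C/CCCCCCOC(=O)N(C(C)C)C(C)C | intermediate
7 | 2-bromo-1-methoxy-3-methylbenzene (2-bromo-3-methylanisole) | COc1cccc(C)c1Br | starting material
8 | 2-bromo-1-(bromomethyl)-3-methoxybenzene | COc1cccc(CBr)c1Br | intermediate
9 | (1S,7E)-1-lithiohexadec-7-en-1-yl N,N-diisopropylcarbamate, present as its (−)-sparteine complex | CCCCCCCC/C=C/CCCCC[C@H]([Li])OC(=O)N(C(C)C)C(C)C | intermediate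
10 | (2R,8E)-1-(2-bromo-3-methoxyphenyl)heptadec-8-en-2-yl N,N-diisopropylcarbamate | CCCCCCCC/C=C/CCCCC[C@H](Cc1cccc(OC)c1Br)OC(=O)N(C(C)C)C(C)C | intermediate
11 | (2R,8E)-1-(2-lithio-3-methoxyphenyl)heptadec-8-en-2-yl N,N-diisopropylcarbamate | CCCCCCCC/C=C/CCCCC[C@H](Cc1cccc(OC)c1[Li])OC(=O)N(C(C)C)C(C)C | intermediate
12 | N,N-diisopropyl-2-[(2R,8E)-2-hydroxyheptadec-8-en-1-yl]-6-methoxybenzamide | CCCCCCCC/C=C/CCCCC[C@@H](O)Cc1cccc(OC)c1C(=O)N(C(C)C)C(C)C | intermediate
13 | (3R)-8-methoxy-3-[(6E)-pentadec-6-en-1-yl]-3,4-dihydro-1H-isochromen-1-one | CCCCCCCC/C=C/CCCCC[C@@H]1Cc2cccc(OC)c2C(=O)O1 | intermediate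
14 | (3R)-8-hydroxy-3-[(6E)-pentadec-6-en-1-yl]-3,4-dihydro-1H-isochromen-1-one | CCCCCCCC/C=C/CCCCC[C@@H]1Cc2cccc(O)c2C(=O)O1 | target

Total steps: 7. Longest linear sequence: 6 steps (steps 1, 2, 3, 5, 6, 7).

**Steps most likely to fail**

Step 5. Electron transfer from 9 to the benzylic bromide, or bromine–lithium exchange at the aryl bromide, may erode configurational purity and consume material, and the carbamoyl transfer may stay incomplete. The fallback uses known chemistry, sets out from 6 and 8 and comes back to the route at 13. Copper-catalysed borylation of 8 (CuI, PPh3, LiOMe, B2pin2, DMF, rt) should give 2-[(2-bromo-3-methoxyphenyl)methyl]-4,4,5,5-tetramethyl-1,3,2-dioxaborolane F1. Organolithium 9, made from 6 as in step 5, should add to F1 at −78 °C to give lithium [(2-bromo-3-methoxyphenyl)methyl][(1S,7E)-1-(diisopropylcarbamoyloxy)hexadec-7-en-1-yl](pinacolato)borate F2. On warming with MgBr2·OEt2 this should undergo the Matteson-type 1,2-metallate rearrangement (benzyl shift from boron to carbon with inversion at carbon and loss of the carbamate) to 2-[(2R,8E)-1-(2-bromo-3-methoxyphenyl)heptadec-8-en-2-yl]-4,4,5,5-tetramethyl-1,3,2-dioxaborolane F3. Oxidation with NaOH/H2O2, which retains configuration, should give (2R,8E)-1-(2-bromo-3-methoxyphenyl)heptadec-8-en-2-ol F4. Palladium-catalysed alkoxycarbonylation of the aryl bromide by the tethered hydroxyl (Pd(OAc)2, Xantphos, CO at 1 atm, Et3N, PhMe, 100 °C) should then close the lactone 13, so that step 6 is not needed.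

Step 6. The N-to-O acyl transfer may stall at an amide flanked by two ortho substituents, and on forced heating the acid may move the chain double bond. The fallback sets out from 12 and comes back at 13, and it replaces Brønsted-acid catalysis by stoichiometric activation of the amide oxygen at room temperature. O-Methylation with Me3OBF4 (CH2Cl2, rt) should give N-{[2-((2R,8E)-2-hydroxyheptadec-8-en-1-yl)-6-methoxyphenyl](methoxy)methylidene}-N-isopropylpropan-2-aminium tetrafluoroborate F5. Its activated carbon should be captured by the neighbouring hydroxyl, and aqueous NaHCO3 work-up should release diisopropylamine and methanol and leave 13.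

Step 7. The Lewis acid and the hydrogen chloride formed on work-up may add to or shift the chain alkene, or ether cleavage may stay incomplete. The fallback sets out from 13 and comes back at 14, and it changes the mode of cleavage from electrophilic activation of the ether oxygen to SN2 attack at the methyl carbon. NaSEt in DMF at 100 °C, followed by aqueous HCl work-up, should remove the methyl group because the ortho carbonyl makes the phenoxide a good leaving group; any reversible opening of the lactone by thiolate should revert on acidification. This fallback makes no new compound.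

Further compounds
F1 | step 5 | 2-[(2-bromo-3-methoxyphenyl)methyl]-4,4,5,5-tetramethyl-1,3,2-dioxaborolane | COc1cccc(CB2OC(C)(C)C(C)(C)O2)c1Br
F2 | step 5 | lithium [(2-bromo-3-methoxyphenyl)methyl][(1S,7E)-1-(diisopropylcarbamoyloxy)hexadec-7-en-1-yl](pinacolato)borate | [Li+].CCCCCCCC/C=C/CCCCC[C@H]([B-]1(Cc2cccc(OC)c2Br)OC(C)(C)C(C)(C)O1)OC(=O)N(C(C)C)C(C)C
F3 | step 5 | 2-[(2R,8E)-1-(2-bromo-3-methoxyphenyl)heptadec-8-en-2-yl]-4,4,5,5-tetramethyl-1,3,2-dioxaborolane | CCCCCCCC/C=C/CCCCC[C@@H](B1OC(C)(C)C(C)(C)O1)Cc1cccc(OC)c1Br
F4 | step 5 | (2R,8E)-1-(2-bromo-3-methoxyphenyl)heptadec-8-en-2-ol | CCCCCCCC/C=C/CCCCC[C@@H](O)Cc1cccc(OC)c1Br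
F5 | step 6 | N-{[2-((2R,8E)-2-hydroxyheptadec-8-en-1-yl)-6-methoxyphenyl](methoxy)methylidene}-N-isopropylpropan-2-aminium tetrafluoroborate | CCCCCCCC/C=C/CCCCC[C@@H](O)Cc1cccc(OC)c1C(OC)=[N+](C(C)C)C(C)C.F[B-](F)(F)F
F0 | step 7 | none | none
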